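**Retrosynthetic overview**
- The target comes from its tetra-MOM ether. C2 is fixed by a Ru-catalysed transfer-hydrogenation kinetic resolution of the C2-epimeric flavanone.
- Ring C is the only ring that is built, and it is closed last, by oxa-Michael cyclisation of a 2'-hydroxychalcone. Rings A and B are bought as 2,4,6-trihydroxybenzaldehyde and 2,4-dihydroxybenzaldehyde.
- The chalcone comes from a Claisen–Schmidt condensation. The acetyl group of ring A is placed ortho to the single free phenol (formylation, MeMgBr, oxidation), so only the 8-alkyl flavanone can form.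
- Side chain: the isopropenyl group comes from a CH2OH arm (CHO, MeCH(OH), COMe, C(Me)=CH2). The CH2CH2C(Me)=CH2 arm comes from a CH2I arm and 2-methylallyl Grignard with CuI.
- Both arms come from a prochiral 2-(arylmethyl)propane-1,3-diol (Knoevenagel, NaBH4, LiAlH4). A lipase desymmetrises it and sets the first stereocentre.

Abbreviations: MOM = methoxymethyl; TBDPS = tert-butyldiphenylsilyl; allyl = prop-2-en-1-yl; Ar = 2-(allyloxy)-4,6-bis(methoxymethoxy)phenyl; R1 = (2R)-5-methyl-2-(prop-1-en-2-yl)hex-5-en-1-yl.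
Assumption: the target SMILES is read as 2S at C2 and 2R in the side chain.
Assumption: the lipase acetylates the pro-R CH2OH arm of the diol, the sense expected from the size rule for primary alcohols with Pseudomonas-type lipases; this is recalled, not verified, and is confirmed on the monoacetate by Mosher ester analysis before going on.

**Route**

Step 1
Reactants: 1 2,4,6-trihydroxybenzaldehyde
Product: 2 2-hydroxy-4,6-bis(methoxymethoxy)benzaldehyde
Conditions: MOMCl (2.2 equiv), iPr2NEt (2.5 equiv), CH2Cl2, 0 °C to rt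
Reagents that add atoms: chloromethyl methyl ether (MOMCl), COCCl
Why: Williamson-type O-alkylation with a hard electrophile takes the two free phenols while the phenol hydrogen-bonded to the formyl group stays untouched, which marks the oxygen that will become O1 of ring C.

Step 2
Reactants: 2 2-hydroxy-4,6-bis(methoxymethoxy)benzaldehyde
Product: 3 2-(allyloxy)-4,6-bis(methoxymethoxy)benzaldehyde (ArCHO)
Conditions: allyl bromide (1.5 equiv), K2CO3 (2 equiv), DMF, rt
Reagents that add atoms: allyl bromide, C=CCBr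
Why: Williamson O-allylation masks the remaining phenol with a group orthogonal to MOM that a zerovalent palladium catalyst can later remove without acid or hydrogen.

Step 3
Reactants: 3 2-(allyloxy)-4,6-bis(methoxymethoxy)benzaldehyde; 4 dimethyl malonate
Product: 5 dimethyl 2-(Ar-methylidene)propanedioate
Conditions: piperidine (0.2 equiv), AcOH (0.2 equiv), toluene, 4 Å sieves, 90 °C
Reagents that add atoms: none
Why: Knoevenagel condensation under piperidinium acetate catalysis with removal of water; the hindered electron-rich aldehyde needs heat, but 90 °C is far below the temperature of an aryl allyl ether Claisen rearrangement.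

Step 4
Reactants: 5 dimethyl 2-(Ar-methylidene)propanedioate
Product: 6 dimethyl 2-(Ar-methyl)propanedioate
Conditions: NaBH4 (1.1 equiv), MeOH/THF, 0 °C
Reagents that add atoms: none
Why: Conjugate (1,4) hydride reduction of the doubly activated alkylidene malonate by NaBH4 is fast at 0 °C and leaves the esters and the allyl ether alone.

Step 5
Reactants: 6 dimethyl 2-(Ar-methyl)propanedioate
Product: 7 2-(Ar-methyl)propane-1,3-diol
Conditions: LiAlH4 (3 equiv), THF, 0 °C to rt (inverse addition)
Reagents that add atoms: none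
Why: LiAlH4 ester reduction gives the prochiral diol whose two CH2OH arms are enantiotopic, so no stereocentre exists yet.

Step 6
Reactants: 7 2-(Ar-methyl)propane-1,3-diol
Product: 8 (2R)-2-(Ar-methyl)-3-hydroxypropyl acetate
Conditions: Burkholderia cepacia lipase (immobilised), vinyl acetate (4 equiv), t-BuOMe, 30 °C
Reagents that add atoms: vinyl acetate, C=COC(C)=O
Why: A lipase (a serine hydrolase) carries out an enantiotopos-selective transesterification with the irreversible donor vinyl acetate, acetylating the pro-R arm and so setting the first stereocentre as R by enzymatic desymmetrisation; letting about 5–10 % diacetate form raises the ee of the monoacetate further.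

Step 7
Reactants: 8 (2R)-2-(Ar-methyl)-3-hydroxypropyl acetate
Product: 9 (2S)-2-(Ar-methyl)-3-[(tert-butyldiphenylsilyl)oxy]propyl acetate
Conditions: TBDPSCl (1.2 equiv), imidazole (2.5 equiv), DMF, 0 °C
Reagents that add atoms: tert-butyl(chloro)diphenylsilane (TBDPSCl), CC(C)(C)[Si](Cl)(c1ccccc1)c1ccccc1
Why: Silyl ether formation on the free primary alcohol locks the differentiation of the two arms and is run at 0 °C to outrun 1,3-acyl migration (the descriptor changes only because of CIP priorities).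

Step 8
Reactants: 9 (2S)-2-(Ar-methyl)-3-[(tert-butyldiphenylsilyl)oxy]propyl acetate
Product: 10 (2S)-2-(Ar-methyl)-3-[(tert-butyldiphenylsilyl)oxy]propan-1-ol
Conditions: K2CO3 (0.3 equiv), MeOH, 0 °C
Reagents that add atoms: none
Why: Base-catalysed transesterification (methanolysis) removes the acetate while the bulky TBDPS group neither cleaves nor migrates under these mild conditions.

Step 9
Reactants: 10 (2S)-2-(Ar-methyl)-3-[(tert-butyldiphenylsilyl)oxy]propan-1-ol
Product: 11 [(2R)-2-(Ar-methyl)-3-iodopropoxy](tert-butyl)diphenylsilane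
Conditions: PPh3 (1.5 equiv), imidazole (2 equiv), I2 (1.5 equiv), CH2Cl2, 0 °C to rt
Reagents that add atoms: iodine, II
Why: Appel-type iodination (Garegg–Samuelsson) converts the primary alcohol into the iodide by SN2 displacement at CH2 without touching the adjacent stereocentre.

Step 10
Reactants: 11 [(2R)-2-(Ar-methyl)-3-iodopropoxy](tert-butyl)diphenylsilane
Product: 12 {[(2R)-2-(Ar-methyl)-5-methylhex-5-en-1-yl]oxy}(tert-butyl)diphenylsilane
Conditions: CH2=C(CH3)CH2MgCl (3 equiv), CuI (10 mol %), THF, −30 to 0 °C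
Reagents that add atoms: 2-methylallylmagnesium chloride, C=C(C)C[Mg]Cl
Why: Copper-catalysed sp3–sp3 Grignard cross-coupling (Kochi type) of the primary iodide with the reactive allylic Grignard reagent builds the CH2CH2C(CH3)=CH2 arm, and a 2-methylallyl unit gives the same product by SN2 or SN2' transfer.

Step 11
Reactants: 12 {[(2R)-2-(Ar-methyl)-5-methylhex-5-en-1-yl]oxy}(tert-butyl)diphenylsilane
Product: 13 (2R)-2-(Ar-methyl)-5-methylhex-5-en-1-ol
Conditions: Bu4NF (1.5 equiv), THF, rt
Reagents that add atoms: none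
Why: Fluoride-mediated desilylation driven by the strong Si–F bond frees the second primary alcohol.

Step 12
Reactants: 13 (2R)-2-(Ar-methyl)-5-methylhex-5-en-1-ol
Product: 14 (2R)-2-(Ar-methyl)-5-methylhex-5-enal
Conditions: Dess–Martin periodinane (1.3 equiv), NaHCO3 (5 equiv), CH2Cl2, 0 °C to rt; used at once
Reagents that add atoms: none
Why: Buffered Dess–Martin oxidation gives the α-branched aldehyde under non-basic conditions so that the α-stereocentre is not epimerised.

Step 13
Reactants: 14 (2R)-2-(Ar-methyl)-5-methylhex-5-enal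
Product: 15 (3R)-3-(Ar-methyl)-6-methylhept-6-en-2-ol (both C2 epimers)
Conditions: MeMgBr (1.5 equiv), THF, −78 °C
Reagents that add atoms: methylmagnesium bromide, C[Mg]Br
Why: Grignard 1,2-addition to the aldehyde at low temperature installs the methyl group; the new carbinol centre forms unselectively and is erased in the next step.

Step 14
Reactants: 15 (3R)-3-(Ar-methyl)-6-methylhept-6-en-2-ol
Product: 16 (3R)-3-(Ar-methyl)-6-methylhept-6-en-2-one
Conditions: Dess–Martin periodinane (1.5 equiv), NaHCO3 (5 equiv), CH2Cl2, rt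
Reagents that add atoms: none
Why: Dess–Martin oxidation of the secondary alcohol gives the methyl ketone without base, so the α-stereocentre keeps its configuration.

Step 15
Reactants: 16 (3R)-3-(Ar-methyl)-6-methylhept-6-en-2-one
Product: 17 1-(allyloxy)-3,5-bis(methoxymethoxy)-2-R1-benzene
Conditions: Ph3PCH3Br (2.0 equiv), KOtBu (1.9 equiv), THF, 0 °C to rt
Reagents that add atoms: methyltriphenylphosphonium bromide, C[P+](c1ccccc1)(c1ccccc1)c1ccccc1.[Br-]
Why: Wittig methylenation turns the acetyl group into the isopropenyl group; a slight deficit of base leaves no free alkoxide and a methyl ketone enolises towards CH3, so the α-stereocentre survives and is no longer epimerisable afterwards.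

Step 16
Reactants: 17 1-(allyloxy)-3,5-bis(methoxymethoxy)-2-R1-benzene
Product: 18 3,5-bis(methoxymethoxy)-2-R1-phenol
Conditions: Pd(PPh3)4 (5 mol %), morpholine (5 equiv), THF, rt
Reagents that add atoms: none
Why: Tsuji–Trost deallylation: the zerovalent palladium catalyst ionises the aryl allyl ether to a π-allyl complex that morpholine captures, while the unactivated 1,1-disubstituted alkenes and the MOM ethers are inert.

Step 17
Reactants: 18 3,5-bis(methoxymethoxy)-2-R1-phenol
Product: 20 2-hydroxy-4,6-bis(methoxymethoxy)-3-R1-benzaldehyde, via hydroxymethylphenol 19 (not isolated)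
Conditions: MgCl2 (3 equiv), Et3N (5 equiv), paraformaldehyde (7 equiv), MeCN, 80 °C
Reagents that add atoms: paraformaldehyde (as formaldehyde), C=O
Why: Casnati–Skattebøl ortho-formylation: the magnesium phenoxide delivers formaldehyde only to the free position ortho to the phenol (the other ortho position carries the side chain) and a second formaldehyde oxidises the benzylic alkoxide by hydride transfer, so the carbonyl carbon sits exactly between the free OH and an OMOM group.

Step 18
Reactants: 20 2-hydroxy-4,6-bis(methoxymethoxy)-3-R1-benzaldehyde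
Product: 21 2-(1-hydroxyethyl)-3,5-bis(methoxymethoxy)-6-R1-phenol (both carbinol epimers)
Conditions: MeMgBr (3 equiv), THF, −20 to 0 °C; crude product used directly
Reagents that add atoms: methylmagnesium bromide, C[Mg]Br
Why: Grignard addition to the salicylaldehyde (one equivalent is consumed by the phenol) gives the benzylic alcohol, whose configuration is irrelevant.

Step 19
Reactants: 21 2-(1-hydroxyethyl)-3,5-bis(methoxymethoxy)-6-R1-phenol
Product: 22 1-[2-hydroxy-4,6-bis(methoxymethoxy)-3-R1-phenyl]ethan-1-one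
Conditions: MnO2 (20 equiv), CH2Cl2, rt
Reagents that add atoms: none
Why: MnO2 oxidises the electron-rich benzylic alcohol selectively to the hydrogen-bonded 2-hydroxyacetophenone and does not touch the alkenes.

Step 20
Reactants: 23 2,4-dihydroxybenzaldehyde
Product: 24 2,4-bis(methoxymethoxy)benzaldehyde
Conditions: MOMCl (3 equiv), iPr2NEt (4 equiv), CH2Cl2, 0 to 40 °C
Reagents that add atoms: chloromethyl methyl ether (MOMCl), COCCl
Why: Exhaustive Williamson-type MOM protection of both phenols of the ring B aldehyde prevents phenoxide deactivation in the aldol step and flavylium formation at the chalcone stage.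

Step 21
Reactants: 22 1-[2-hydroxy-4,6-bis(methoxymethoxy)-3-R1-phenyl]ethan-1-one; 24 2,4-bis(methoxymethoxy)benzaldehyde
Product: 26 (2E)-3-[2,4-bis(methoxymethoxy)phenyl]-1-[2-hydroxy-4,6-bis(methoxymethoxy)-3-R1-phenyl]prop-2-en-1-one, via aldol adduct 25 (not isolated)
Conditions: KOH (50 % aq, 15 equiv), EtOH, rt, 48 h
Reagents that add atoms: none
Why: Claisen–Schmidt (crossed aldol) condensation of the acetophenone enolate with the non-enolisable aldehyde followed by E1cB dehydration gives the E-chalcone.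

Step 22
Reactants: 26 the E-chalcone
Product: 27 (2RS)-2-[2,4-bis(methoxymethoxy)phenyl]-5,7-bis(methoxymethoxy)-8-R1-2,3-dihydro-4H-chromen-4-one (about 1:1 mixture of C2 epimers)
Conditions: NaOAc (10 equiv), EtOH, reflux, 24–48 h; recovered chalcone recycled
Reagents that add atoms: none
Why: Base-mediated 6-endo oxa-Michael cyclisation closes ring C through the only free ortho phenol, so only the 8-substituted flavanone can form; C2 forms without control and is corrected in the next step.

Step 23
Reactants: 27 the C2-epimeric flavanone mixture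
Product: 28 (2S)-2-[2,4-bis(methoxymethoxy)phenyl]-5,7-bis(methoxymethoxy)-8-R1-2,3-dihydro-4H-chromen-4-one
Conditions: RuCl[(R,R)-TsDPEN](p-cymene) (3 mol %), HCO2H/Et3N 5:2, EtOAc, 30 °C, stopped at about 52–55 % conversion
Reagents that add atoms: none
Why: Noyori–Ikariya asymmetric transfer hydrogenation used as a kinetic resolution: the (R,R) catalyst reduces the (2R)-epimer to the cis-(2R,4R)-flavan-4-ol much faster than the (2S)-epimer, which is recovered as the ketone with the required 2S configuration and separated from the alcohol by chromatography.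

Step 24
Reactants: 28 the (2S)-tetra-MOM flavanone
Product: 29 remangiflavanone B, (2S)-2-(2,4-dihydroxyphenyl)-5,7-dihydroxy-8-R1-2,3-dihydro-4H-chromen-4-one
Conditions: HCl (3 M aq)/MeOH 1:4, 40 °C, 3–6 h, monitored
Reagents that add atoms: none
Why: Acid-catalysed acetal solvolysis removes all four MOM groups in methanol; dilute acid and moderate temperature are chosen so that the isopropenyl group and the C2 centre are not affected.

**Compound list**

1 | 2,4,6-trihydroxybenzaldehyde | O=Cc1c(O)cc(O)cc1O | starting material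
2 | 2-hydroxy-4,6-bis(methoxymethoxy)benzaldehyde | O=Cc1c(O)cc(OCOC)cc1OCOC | intermediate
3 | 2-(allyloxy)-4,6-bis(methoxymethoxy)benzaldehyde | O=Cc1c(OCC=C)cc(OCOC)cc1OCOC | intermediate
4 | dimethyl malonate | COC(=O)CC(=O)OC | starting material
5 | dimethyl 2-{[2-(allyloxy)-4,6-bis(methoxymethoxy)phenyl]methylidene}propanedioate | COC(=O)C(=Cc1c(OCC=C)cc(OCOC)cc1OCOC)C(=O)OC | intermediate
6 | dimethyl 2-{[2-(allyloxy)-4,6-bis(methoxymethoxy)phenyl]methyl}propanedioate | COC(=O)C(Cc1c(OCC=C)cc(OCOC)cc1OCOC)C(=O)OC | intermediate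
7 | 2-{[2-(allyloxy)-4,6-bis(methoxymethoxy)phenyl]methyl}propane-1,3-diol | OCC(CO)Cc1c(OCC=C)cc(OCOC)cc1OCOC | intermediate
8 | (2R)-2-(Ar-methyl)-3-hydroxypropyl acetate | CC(=O)OC[C@H](Cc1c(OCC=C)cc(OCOC)cc1OCOC)CO | intermediate
9 | (2S)-2-(Ar-methyl)-3-[(tert-butyldiphenylsilyl)oxy]propyl acetate | CC(=O)OC[C@H](Cc1c(OCC=C)cc(OCOC)cc1OCOC)CO[Si](c1ccccc1)(c1ccccc1)C(C)(C)C | intermediate
10 | (2S)-2-(Ar-methyl)-3-[(tert-butyldiphenylsilyl)oxy]propan-1-ol | OC[C@H](Cc1c(OCC=C)cc(OCOC)cc1OCOC)CO[Si](c1ccccc1)(c1ccccc1)C(C)(C)C | intermediate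
11 | [(2R)-2-(Ar-methyl)-3-iodopropoxy](tert-butyl)diphenylsilane | IC[C@H](Cc1c(OCC=C)cc(OCOC)cc1OCOC)CO[Si](c1ccccc1)(c1ccccc1)C(C)(C)C | intermediate
12 | {[(2R)-2-(Ar-methyl)-5-methylhex-5-en-1-yl]oxy}(tert-butyl)diphenylsilane | C=C(C)CC[C@H](Cc1c(OCC=C)cc(OCOC)cc1OCOC)CO[Si](c1ccccc1)(c1ccccc1)C(C)(C)C | intermediate
13 | (2R)-2-(Ar-methyl)-5-methylhex-5-en-1-ol | C=C(C)CC[C@H](Cc1c(OCC=C)cc(OCOC)cc1OCOC)CO | intermediate
14 | (2R)-2-(Ar-methyl)-5-methylhex-5-enal | C=C(C)CC[C@H](Cc1c(OCC=C)cc(OCOC)cc1OCOC)C=O | intermediate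
15 | (3R)-3-(Ar-methyl)-6-methylhept-6-en-2-ol, both C2 epimers | C=C(C)CC[C@H](Cc1c(OCC=C)cc(OCOC)cc1OCOC)C(C)O | intermediate
16 | (3R)-3-(Ar-methyl)-6-methylhept-6-en-2-one | C=C(C)CC[C@H](Cc1c(OCC=C)cc(OCOC)cc1OCOC)C(C)=O | intermediate
17 | 1-(allyloxy)-3,5-bis(methoxymethoxy)-2-[(2R)-5-methyl-2-(prop-1-en-2-yl)hex-5-en-1-yl]benzene | C=C(C)CC[C@H](Cc1c(OCC=C)cc(OCOC)cc1OCOC)C(C)=C | intermediate
18 | 3,5-bis(methoxymethoxy)-2-[(2R)-5-methyl-2-(prop-1-en-2-yl)hex-5-en-1-yl]phenol | C=C(C)CC[C@H](Cc1c(O)cc(OCOC)cc1OCOC)C(C)=C | intermediate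
19 | 2-(hydroxymethyl)-3,5-bis(methoxymethoxy)-6-[(2R)-5-methyl-2-(prop-1-en-2-yl)hex-5-en-1-yl]phenol | C=C(C)CC[C@H](Cc1c(O)c(CO)c(OCOC)cc1OCOC)C(C)=C | intermediate (not isolated)
20 | 2-hydroxy-4,6-bis(methoxymethoxy)-3-[(2R)-5-methyl-2-(prop-1-en-2-yl)hex-5-en-1-yl]benzaldehyde | C=C(C)CC[C@H](Cc1c(O)c(C=O)c(OCOC)cc1OCOC)C(C)=C | intermediate
21 | 2-(1-hydroxyethyl)-3,5-bis(methoxymethoxy)-6-[(2R)-5-methyl-2-(prop-1-en-2-yl)hex-5-en-1-yl]phenol, both carbinol epimers | C=C(C)CC[C@H](Cc1c(O)c(C(C)O)c(OCOC)cc1OCOC)C(C)=C | intermediate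
22 | 1-{2-hydroxy-4,6-bis(methoxymethoxy)-3-[(2R)-5-methyl-2-(prop-1-en-2-yl)hex-5-en-1-yl]phenyl}ethan-1-one | C=C(C)CC[C@H](Cc1c(O)c(C(C)=O)c(OCOC)cc1OCOC)C(C)=C | intermediate
23 | 2,4-dihydroxybenzaldehyde | O=Cc1ccc(O)cc1O | starting material
24 | 2,4-bis(methoxymethoxy)benzaldehyde | O=Cc1ccc(OCOC)cc1OCOC | intermediate
25 | 3-[2,4-bis(methoxymethoxy)phenyl]-3-hydroxy-1-{2-hydroxy-4,6-bis(methoxymethoxy)-3-[(2R)-5-methyl-2-(prop-1-en-2-yl)hex-5-en-1-yl]phenyl}propan-1-one | C=C(C)CC[C@H](Cc1c(O)c(C(=O)CC(O)c2ccc(OCOC)cc2OCOC)c(OCOC)cc1OCOC)C(C)=C | intermediate (not isolated)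
26 | (2E)-3-[2,4-bis(methoxymethoxy)phenyl]-1-{2-hydroxy-4,6-bis(methoxymethoxy)-3-[(2R)-5-methyl-2-(prop-1-en-2-yl)hex-5-en-1-yl]phenyl}prop-2-en-1-one | C=C(C)CC[C@H](Cc1c(O)c(C(=O)/C=C/c2ccc(OCOC)cc2OCOC)c(OCOC)cc1OCOC)C(C)=C | intermediate
27 | (2RS)-2-[2,4-bis(methoxymethoxy)phenyl]-5,7-bis(methoxymethoxy)-8-[(2R)-5-methyl-2-(prop-1-en-2-yl)hex-5-en-1-yl]-2,3-dihydro-4H-chromen-4-one, 1:1 C2 epimers | C=C(C)CC[C@H](Cc1c(OCOC)cc(OCOC)c2c1OC(c1ccc(OCOC)cc1OCOC)CC2=O)C(=C)C | intermediate
28 | (2S)-2-[2,4-bis(methoxymethoxy)phenyl]-5,7-bis(methoxymethoxy)-8-[(2R)-5-methyl-2-(prop-1-en-2-yl)hex-5-en-1-yl]-2,3-dihydro-4H-chromen-4-one | C=C(C)CC[C@H](Cc1c(OCOC)cc(OCOC)c2c1O[C@H](c1ccc(OCOC)cc1OCOC)CC2=O)C(=C)C | intermediate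
29 | remangiflavanone B, (2S)-2-(2,4-dihydroxyphenyl)-5,7-dihydroxy-8-[(2R)-5-methyl-2-(prop-1-en-2-yl)hex-5-en-1-yl]-2,3-dihydro-4H-chromen-4-one | C=C(C)CC[C@H](Cc1c(O)cc(O)c2c1O[C@H](c1ccc(O)cc1O)CC2=O)C(=C)C | target

**Step count and risks**

Total step count: 24. Longest linear sequence: 23 steps (steps 1–19 and 21–24, from 1 to 29); step 20 is the only side branch.

The three steps most likely to fail, each with a fallback:

First, step 24. The acid that cleaves the MOM ethers can also protonate the isopropenyl group, which then closes a dimethylchroman ring with the neighbouring 7-OH, or it can add methanol to the alkenes. The fallback sets out from 28 and avoids any Brønsted acid. Me3SiOTf with 2,2'-bipyridyl in CH2Cl2 at 0 °C exchanges each aryl MOM ether for a trimethylsilyl ether and gives the tetrakis(trimethylsilyl) ether F1. Brief stirring of F1 with water in MeOH at rt hydrolyses the aryl silyl ethers, and the route is rejoined at 29.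

Second, step 23. The 5-OMOM group and the bulky 8-substituent may slow the transfer hydrogenation or lower its selectivity between the C2 epimers. The fallback sets out from 27 and replaces the catalytic resolution by a physical separation with recycling. Preparative HPLC on a cellulose tris(3,5-dimethylphenylcarbamate) phase separates 28 from the (2R)-epimer F2. F2 is heated with NaOAc in EtOH, which re-opens it to chalcone 26 and returns the 1:1 mixture 27 for another pass. The route is rejoined at 28.

Third, step 18 (with the oxidation that follows). The electron-rich ortho-hydroxybenzylic alcohol 21 can lose water to an ortho-quinone methide before MnO2 has oxidised it. The fallback sets out from 20 and masks the phenol first. Allyl bromide and K2CO3 in DMF give the 2-(allyloxy)benzaldehyde F3. MeMgBr in THF at −78 °C gives the 1-[2-(allyloxy)aryl]ethanol F4, which cannot form a quinone methide. Dess–Martin periodinane gives the 2-(allyloxy)acetophenone F5, and Pd(PPh3)4 with morpholine removes the allyl group. The route is rejoined at 22.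

**Further compounds**

F1 | step 24 | (2S)-2-[2,4-bis(trimethylsilyloxy)phenyl]-5,7-bis(trimethylsilyloxy)-8-[(2R)-5-methyl-2-(prop-1-en-2-yl)hex-5-en-1-yl]-2,3-dihydro-4H-chromen-4-one | C=C(C)CC[C@H](Cc1c(O[Si](C)(C)C)cc(O[Si](C)(C)C)c2c1O[C@H](c1ccc(O[Si](C)(C)C)cc1O[Si](C)(C)C)CC2=O)C(=C)C
F2 | step 23 | (2R)-2-[2,4-bis(methoxymethoxy)phenyl]-5,7-bis(methoxymethoxy)-8-[(2R)-5-methyl-2-(prop-1-en-2-yl)hex-5-en-1-yl]-2,3-dihydro-4H-chromen-4-one | C=C(C)CC[C@H](Cc1c(OCOC)cc(OCOC)c2c1O[C@@H](c1ccc(OCOC)cc1OCOC)CC2=O)C(=C)C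
F3 | step 18 | 2-(allyloxy)-4,6-bis(methoxymethoxy)-3-[(2R)-5-methyl-2-(prop-1-en-2-yl)hex-5-en-1-yl]benzaldehyde | C=C(C)CC[C@H](Cc1c(OCC=C)c(C=O)c(OCOC)cc1OCOC)C(C)=C
F4 | step 18 | 1-{2-(allyloxy)-4,6-bis(methoxymethoxy)-3-[(2R)-5-methyl-2-(prop-1-en-2-yl)hex-5-en-1-yl]phenyl}ethan-1-ol, both carbinol epimers | C=C(C)CC[C@H](Cc1c(OCC=C)c(C(C)O)c(OCOC)cc1OCOC)C(C)=C
F5 | step 18 | 1-{2-(allyloxy)-4,6-bis(methoxymethoxy)-3-[(2R)-5-methyl-2-(prop-1-en-2-yl)hex-5-en-1-yl]phenyl}ethan-1-one | C=C(C)CC[C@H](Cc1c(OCC=C)c(C(C)=O)c(OCOC)cc1OCOC)C(C)=C
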